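The numbers in the tables are simulated on assumed constants; the scatter is artificial.

1. 4 questions stand below, and they lean on how the red run, the asked flask followed so far, behaves late.

| flask | solid substrate | reagent | temperature | remark | time |
|---|---|---|---|---|---|
| red | 40 mM | 40 mM | −20 °C | the very flask that is asked about, followed so far |  |
| flask | 40 mM | 40.0 mM | −20 °C |  | 20 h |

red run (percent of the solid substrate charged)

| time / h | target / % | solid substrate / % |
|---|---|---|
| 1.33 | 26 | 46 |
| 3.00 | 52 | 5 |
| 6.00 | 66 | 0 |
| 15.0 | 58 | 0 |

(readings scatter by 2 percentage points)

- solid substrate is a solid; its amount is given per volume of the solution
- target that was removed still counts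
- at the start none of the solid substrate is in solution
- the earlier runs do not show what temperature does; that part of a forecast is a guess
- additions bring no volume worth counting

- winter: at 20 h raise the temperature by 20 K, then wait 40 h
- autumn: at 20 h add reagent, 50.0 % of the amount charged, then wait 40 h
- noon: change nothing and wait 40 h more
- summer: at 20 h take out 90 % of the target then present, then wait 40 h

- target, in percent of the solid substrate first charged, at 20 h
- what to do for the largest gain in target; "none" if nothing gains more than 2 percentage points (winter / autumn / noon / summer / none)
- target present, with what was taken out counted in, in percent of the solid substrate first charged, after autumn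
- target present, with what was taken out counted in, in percent of the solid substrate first charged, after noon

2. Start of the red run: the charges give 1.00 equivalents of reagent per solid substrate. Late end: target reads 58 % at 15.0 h, with solid substrate at 0 %. Joining the two ends gives 0.580, the reagent yield, the fraction of the substrate charge standing as target per equivalent of reagent charged. It is a reading and carries a scatter of 2 percentage points.

3. At 15.0 h a share of 42.0 % of the charge is neither target nor solid in the red run. The question turned round: for autumn to gain, that fraction would have to be substrate still waiting for reagent, and target should hold or climb once the solid is gone. In the red run target instead falls from 66 % to 58 %, a drop larger than the scatter.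

4. My own reckoning: at 20 h target stands a little below the yield 0.580, and noon and autumn bring no gain. Summer and winter stay open; what temperature does is a guess here. The forecast differs by choosing: 55 % now, 45 % after autumn, 44 % after noon, and summer as best, on the ground "Removing target protects it under either picture".

5. The flask gives 54.6 %, 51.3 % after autumn and 50.6 % after noon. The best option is winter, with a gain of 30 points against 20 points for summer.

    dissolved substrate + reagent → target (k = 0.00720 /M/s, Ea = 45.0 kJ/mol)
    solid substrate ⇌ dissolved substrate, rate k2*(cs2 - [dissolved substrate]) while solid is left; crystals form when [dissolved substrate] > cs2 (solubility = 22.0 mM, k = 3.10 × 10⁻⁴ /s)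
    target ⇌ isomer of the product (K = 0.950, k = 1.80 × 10⁻⁵ /s, Ea = 87.0 kJ/mol, ΔH = −48.0 kJ/mol)
    (constants at −20 °C)

At 20.0 h the flask holds 40.4 % isomer of the product beside 54.6 % target, and the relaxation half-life of that step alone, both ways together, is 5.21 h, shorter than 20 h. The yield 0.580 applied to the 95.0 % of the reagent charge spent in the flask at that time gives 55.1 %.

6. The neighbour flask is the same flask with 24 mM of reagent, or 0.600 equiv. There the yield gives 34.8 %. The computed neighbour flask holds 33.9 % target at 20 h, with reagent, its limiting reagent, down to 0.024 % of its charge.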